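The constants used here are assumed; the result is computed.

A one-step world, substrate plus reagent giving target and nothing besides, turns equal charges wholly into target. This flask has side steps that also take reagent, and a short meeting reckoned their cost.

substrate 0.024 M; reagent in the second phase 0.0240 M; time 3.0 d; volume of the second phase over the first 0.50

- target and crystals together at 3.0 d, in percent of the substrate charged
- the change that raises the amount of target and crystals together at 3.0 d, in percent of the substrate charged most ("none" if none brings more than 2 percentage points) (eta / beta / delta / zeta / none)
- amount of target and crystals together at 3.0 d, in percent of the substrate charged, after eta

- eta: doubling the amount of reagent in the second phase, all else as stated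
- beta: doubling the solubility in step 5, all else as stated
- delta: doubling the dissolution coefficient of step 5, all else as stated
- zeta: doubling the transfer coefficient of step 1, all else as stated

- amounts and yields of target count crystals too
- in the second phase: reagent in the second phase; everything else is in the first
- charges count per volume of the first phase; a concentration in a rate is the amount of a species over the volume of its own phase; every rate counts per litre of the first phase
- given per volume of solution although it is solid: crystals
- run time (flask): 3.0 d

    reagent in the reaction phase ⇌ reagent in the second phase, rate k1*([reagent in the reaction phase] - [reagent in the second phase]/K1) per volume of the first phase (K1 = 0.81, k1 = 0.0294 min⁻¹)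
    substrate + reagent in the reaction phase → target (k2 = 0.642 M⁻¹ min⁻¹)
    reagent in the reaction phase + target → over-reacted product (k3 = 0.284 M⁻¹ min⁻¹)
    reagent in the reaction phase + target → over-reaction product (k4 = 0.0782 M⁻¹ min⁻¹)
    crystals ⇌ target, rate k5*(cs5 - [target]) while solid is left; crystals form when [target] > cs5 (cs5 = 2.1 mM, k5 = 0.0150 min⁻¹)
    reagent in the reaction phase → decomposed reagent (k6 = 7.96 × 10⁻⁴ min⁻¹)

Minutes. The process chemist opened. Decomposition halves the reagent in the reaction phase in 0.60 d, shorter than the run of 3.0 d, so she proposed reckoning the end of the reaction, not a time course, with the reagent of both phases as the likely limiting reagent.

I argued that each step using reagent is first order in the reagent in the reaction phase, so its concentration cancels when the steps are compared. Dissolved target starts at nothing, climbs past solubility and returns, and I judged its mean as 4.20 mM, twice the solubility. What remains is the side drain 0.00232 min⁻¹: the summed constants of steps 3 and 4 times the mean dissolved target, plus the decomposition constant.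

With equal charges, reagent lost to the drain equals substrate left. Dividing the drain by the constant of step 2 and the substrate charge gives 0.150. Replacing the substrate curve by the straight mean of its ends leaves 20.0%. The logarithmic mean of that curve, checked on this figure, leaves 24.2%. I took the middle, 22.1%. Over-reaction also removes target, so my yield was 63.4%. My reckoning stopped there.

The author of the forecast, stepping by hand, reported 64%, above mine, then 43% after eta, and named delta as best: “Delta cuts supersaturation, so it helps most.”

The simulation gives 63.7%, with 22% of the substrate left and 1.45 × 10⁻⁹ M of reagent in the reaction phase at 3.00 d. The best change is delta, at 3.9 percentage points; eta brings −22 points, beta −5.9 points, zeta −0.14 points, and eta ends at 41.5%.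

In this flask, over-reacted product, over-reaction product and decomposed reagent took 5.29 mM of reagent, against 5.29 mM of substrate left. The neighbour flask with 0.041 M of substrate charges less reagent than substrate. The same drain, with mean substrate 29.0 mM, makes 21.3 mM of target before over-reaction, leaving 48.0% of its substrate and yielding 47.8%. That neighbour flask ends with 49.2% of its substrate left and a yield of 45.1%.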